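The constants hand me a kinetic resolution, and from them I choose the temperature of the next run.

    partner + catalyst + left-handed substrate → catalyst + left-handed product (k1 = 1400 M⁻² s⁻¹, Ea1 = 39.0 kJ mol⁻¹)
    partner + precatalyst → catalyst + spent reagent (k2 = 15 M⁻¹ s⁻¹, Ea2 = 43.0 kJ mol⁻¹)
    partner + catalyst + right-handed substrate → catalyst + right-handed product (k3 = 460 M⁻² s⁻¹, Ea3 = 42.0 kJ mol⁻¹)
    (constants at 70 °C)

| flask | left-handed substrate | partner | precatalyst | right-handed substrate | temperature | time |
|---|---|---|---|---|---|---|
| Monday's | 20 mM | 1.10 equiv | 3.9 mol% | 20 mM | 100 °C | 4.0 min |
| Friday's | 20 mM | 1.10 equiv | 3.9 mol% | 20 mM | 70 °C | 4.0 min |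
| Wednesday's | 20 mM | 1.10 equiv | 3.9 mol% | 20 mM | 130 °C | 4.0 min |

- catalyst is single-handed; left-handed substrate and right-handed substrate are mirror images of each other, charged as a racemate, each of them at the stated concentration
- constants are those at 70 °C; use the activation energies for any other temperature
- an excess is the difference of the two amounts in percent of their sum
- an excess is below zero if the other one leads

- which flask leads in excess of left-handed product over right-handed product ("all alike" within 1.5 percentage points) (Monday's / Friday's / Wednesday's / all alike)
- excess of left-handed product over right-handed product at the end, Monday's
- excess of left-handed product over right-handed product at the end, Friday's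
- excess of left-handed product over right-handed product at the end, Wednesday's

**The ratio.** Both substrates meet the same c(catalyst) and c(partner) at every moment. So the logarithm of the right-handed fraction left is r times the logarithm of the left-handed fraction left, where r is step 3's constant over step 1's. At 70 °C, 0.329 is this resolution ratio, k3 over k1, the inverse of the selectivity factor. A lower r means a sharper separation, and the excess at the first moment is (1 − r)/(1 + r), here 50.5%.

**Temperature.** From 70 °C to 130 °C, step 3 speeds up by a factor of 8.9 and step 1 by 7.6, since the activation energy of step 3 is 42.0 kJ mol⁻¹ and that of step 1 is 39.0 kJ mol⁻¹. So r climbs to 0.384 on Wednesday's, with a first-moment excess of 44.5%.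

**The ceiling.** Once activation has taken its share, 21.2 mM of partner faces 40.0 mM of substrate, so partner is the limiting reagent and conversion stops near 53.1%. With the catalyst formed, partner's opening lifetime at 70 °C is 34.5 s, against 4.0 min, though it lengthens as substrate falls.

**My decision.** Monday's, Friday's and Wednesday's carry the same charge, so I rank them by r. I would run cold, at 70 °C, and leave the charge unchanged. My reckoning stops at this order.

**The forecast.** It also names Friday's and goes on to numbers: 33.1% for Monday's, 36.3% for Friday's and 31% for Wednesday's. Its ground for the stop is that “the products stop when it runs out”, "it" being the partner.

**The result.** Friday's leads with 36.3%, against 33.1% on Monday's and 31.0% on Wednesday's, as the forecast said. That gain of 5.3 percentage points over Wednesday's comes at a conversion of 51.4% against 53.0%, with 3.0% of Friday's partner left at the end. Friday's left-handed substrate stands at 30% of its charge, and raised to the power r that gives 67.3% for the right-handed one. The flask holds 67%.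

**A neighbour.** This flask is Friday's with 1.90 equiv of partner, and 4.6% of its left-handed substrate remains. The power gives 36.3% of right-handed substrate left and an excess of 19.9%. The computed flask holds 36.2% of that charge, with an excess of 19.9%.

(The numbers of this flask are assumed; the result is computed.)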